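Both pyranone rings C are opened at O1–C2 and C2–C3 (and at O1''–C2'' and C2''–C3''). This reduces the target to a racemic 3,3'-diacetyl hexaoxygenated biphenyl and two aroyl groups. The feature exploited is that each future C3 is an acetyl methyl carbon ortho to the future ring oxygen. In the anisyl unit this is O1 on C8a, next to the axis carbon C8. In the other unit it is O1'' on C8a'', para to the axis carbon C6''. One base treatment moves an anisoyl and a 4-benzyloxybenzoyl group from these two oxygens to the two methyl carbons. The precursor is therefore the biaryl bis(acetophenone) diester, with its five other phenolic oxygens benzylated.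

Key step: step 12

Remarks on the chemistry
- Assumption: the SMILES carries no axial descriptor, so the configurationally stable C8–C6'' axis is built in racemic form.
- Design: the two ester-bearing oxygens are never free at the same time. The oxygen para to the axis stays masked as a MOM ether until the crowded phenol beside the axis has been anisoylated. Each aroyl chloride therefore meets a single phenol, and no rate difference between two phenols is needed.
- Checkpoint: the site of iodination in steps 2 and 5 fixes which unit becomes 8-linked and which 6''-linked. It should be confirmed by HMBC from the chelated OH proton to the iodine-bearing carbon before material is carried on.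

Step 1
Reactants: 1 2,4,6-trihydroxyacetophenone; 2 benzyl bromide
Product: 3 1-[2,4-bis(benzyloxy)-6-hydroxyphenyl]ethanone
Conditions: BnBr (2.1 equiv), K2CO3 (2.2 equiv), DMF, rt to 50 °C
Reagents that add atoms: benzyl bromide 2, BrCc1ccccc1
Why: Williamson ether synthesis: the acidic 4-OH and one of the two ortho OH groups are alkylated, after which the last OH is tied up in a strong hydrogen bond to the acetyl oxygen and is not benzylated by K2CO3/BnBr at this temperature.

Step 2
Reactants: 3 1-[2,4-bis(benzyloxy)-6-hydroxyphenyl]ethanone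
Product: 4 1-[4,6-bis(benzyloxy)-2-hydroxy-3-iodophenyl]ethanone
Conditions: NIS (1.0 equiv), TFA (cat.), MeCN, 0 °C to rt, dark
Reagents that add atoms: N-iodosuccinimide, O=C1CCC(=O)N1I
Why: Electrophilic aromatic iodination of a 2-hydroxy-4,6-dialkoxyacetophenone goes to C3, the carbon ortho to the chelated phenol and para to the 6-alkoxy group, and one equivalent of NIS should stop at the monoiodide.

Step 3
Reactants: 1 2,4,6-trihydroxyacetophenone; 2 benzyl bromide
Product: 5 1-[4-(benzyloxy)-2,6-dihydroxyphenyl]ethanone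
Conditions: BnBr (1.0 equiv, slow addition), K2CO3 (1.0 equiv), DMF, 0 °C to rt
Reagents that add atoms: benzyl bromide 2, BrCc1ccccc1
Why: Williamson ether synthesis with one equivalent each of base and halide selects the 4-OH, which is the most acidic phenol and the only one that takes no part in chelation, and any over-benzylated material is compound 3 and can enter step 2.

Step 4
Reactants: 5 1-[4-(benzyloxy)-2,6-dihydroxyphenyl]ethanone
Product: 6 1-[4-(benzyloxy)-2-hydroxy-6-(methoxymethoxy)phenyl]ethanone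
Conditions: MOMCl (1.05 equiv), i-Pr2NEt (1.2 equiv), CH2Cl2, 0 °C
Reagents that add atoms: chloromethyl methyl ether, COCCl
Why: Acetal protection by O-alkylation: the two ortho phenols of 5 are equivalent, so no regiochemical question arises, and the remaining chelated OH reacts far more slowly, so the reaction should stop at the mono-MOM ether.

Step 5
Reactants: 6 1-[4-(benzyloxy)-2-hydroxy-6-(methoxymethoxy)phenyl]ethanone
Product: 7 1-[4-(benzyloxy)-2-hydroxy-3-iodo-6-(methoxymethoxy)phenyl]ethanone
Conditions: NIS (1.0 equiv), DMF, 0 °C to rt, dark, no acid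
Reagents that add atoms: N-iodosuccinimide, O=C1CCC(=O)N1I
Why: Electrophilic aromatic iodination directed as in step 2 to the carbon ortho to the chelated OH, which places iodine para to the MOM-bearing oxygen and so encodes the 6''-linkage, and the acid-free medium spares the acetal.

Step 6
Reactants: 7 1-[4-(benzyloxy)-2-hydroxy-3-iodo-6-(methoxymethoxy)phenyl]ethanone; 2 benzyl bromide
Product: 8 1-[2,4-bis(benzyloxy)-3-iodo-6-(methoxymethoxy)phenyl]ethanone
Conditions: BnBr (1.3 equiv), K2CO3 (2 equiv), DMF, 60 °C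
Reagents that add atoms: benzyl bromide 2, BrCc1ccccc1
Why: Williamson ether synthesis on the only remaining phenol, whose chelation and flanking iodine are overcome by heat in a dipolar aprotic solvent.

Step 7
Reactants: 8 1-[2,4-bis(benzyloxy)-3-iodo-6-(methoxymethoxy)phenyl]ethanone
Product: 9 1-[2,4-bis(benzyloxy)-6-(methoxymethoxy)-3-(4,4,5,5-tetramethyl-1,3,2-dioxaborolan-2-yl)phenyl]ethanone
Conditions: HBpin (2.5 equiv), PdCl2(MeCN)2 (3 mol %), SPhos (12 mol %), Et3N (3 equiv), 1,4-dioxane, 90 °C
Reagents that add atoms: pinacolborane, CC1(C)OBOC1(C)C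
Why: Masuda-type palladium-catalysed borylation with pinacolborane, in which the SPhos catalyst accepts aryl iodides with two ortho substituents and the ketone, acetal and benzyl ethers are inert to HBpin/Et3N.

Step 8
Reactants: 4 1-[4,6-bis(benzyloxy)-2-hydroxy-3-iodophenyl]ethanone; 9 1-[2,4-bis(benzyloxy)-6-(methoxymethoxy)-3-(4,4,5,5-tetramethyl-1,3,2-dioxaborolan-2-yl)phenyl]ethanone
Product: 10 1,1'-[2',4,6,6'-tetrakis(benzyloxy)-2-hydroxy-4'-(methoxymethoxy)biphenyl-3,3'-diyl]diethanone (racemic axis)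
Conditions: Pd(OAc)2 (5 mol %), SPhos (10 mol %), K3PO4 (4 equiv), toluene/H2O 10:1, degassed, 100 °C; dilute acid work-up
Reagents that add atoms: none
Why: Suzuki-Miyaura coupling, in which the bulky electron-rich SPhos ligand speeds oxidative addition to zerovalent palladium and reductive elimination for biaryls with four slim oxygen ortho substituents, while the unprotected ortho-acyl phenol is carried through as its small potassium phenoxide.

Step 9
Reactants: 10 1,1'-[2',4,6,6'-tetrakis(benzyloxy)-2-hydroxy-4'-(methoxymethoxy)biphenyl-3,3'-diyl]diethanone; 11 4-methoxybenzoyl chloride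
Product: 12 3,3'-diacetyl-2',4,6,6'-tetrakis(benzyloxy)-4'-(methoxymethoxy)biphenyl-2-yl 4-methoxybenzoate
Conditions: 4-MeOC6H4COCl (3 equiv), Et3N (4 equiv), DMAP (0.5 equiv), CH2Cl2, 0 °C to 40 °C
Reagents that add atoms: 4-methoxybenzoyl chloride 11, COc1ccc(cc1)C(Cl)=O
Why: DMAP-catalysed O-acylation of the only free phenol, so the crowded position beside the axis can be forced with excess acid chloride without any question of site, while amine bases are too weak to start acyl transfer to carbon.

Step 10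
Reactants: 12 3,3'-diacetyl-2',4,6,6'-tetrakis(benzyloxy)-4'-(methoxymethoxy)biphenyl-2-yl 4-methoxybenzoate
Product: 13 3,3'-diacetyl-2',4,6,6'-tetrakis(benzyloxy)-4'-hydroxybiphenyl-2-yl 4-methoxybenzoate
Conditions: 3 M aq HCl, THF/i-PrOH 1:1, 45 °C
Reagents that add atoms: none
Why: Acid-catalysed acetal hydrolysis, which is especially easy for a MOM ether ortho to an acetyl group, whereas the benzyl ethers and the shielded aryl anisoate should survive dilute acid in a weakly nucleophilic medium.

Step 11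
Reactants: 13 3,3'-diacetyl-2',4,6,6'-tetrakis(benzyloxy)-4'-hydroxybiphenyl-2-yl 4-methoxybenzoate; 14 4-(benzyloxy)benzoic acid
Product: 16 3,3'-diacetyl-2',4,6,6'-tetrakis(benzyloxy)-4'-{[4-(benzyloxy)benzoyl]oxy}biphenyl-2-yl 4-methoxybenzoate, via 4-(benzyloxy)benzoyl chloride 15 (not isolated)
Conditions: 14, (COCl)2, DMF (cat.), CH2Cl2, rt, evaporate; then 13, Et3N (2 equiv), DMAP (cat.), CH2Cl2, 0 °C to rt
Reagents that add atoms: 4-(benzyloxy)benzoic acid 14, OC(=O)c1ccc(OCc2ccccc2)cc1; oxalyl chloride, O=C(Cl)C(Cl)=O (supplies only the chlorine of 15, which leaves again)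
Why: Acid chloride formation by Vilsmeier-type activation followed by DMAP-catalysed O-acylation of the single, unhindered phenol puts the second aroyl group unambiguously on the oxygen para to the axis.

Step 12
Reactants: 16 3,3'-diacetyl-2',4,6,6'-tetrakis(benzyloxy)-4'-{[4-(benzyloxy)benzoyl]oxy}biphenyl-2-yl 4-methoxybenzoate
Product: 17 1-[2',4,6,6'-tetrakis(benzyloxy)-3'-{3-[4-(benzyloxy)phenyl]-3-oxopropanoyl}-2,4'-dihydroxybiphenyl-3-yl]-3-(4-methoxyphenyl)propane-1,3-dione
Conditions: LiN(SiMe3)2 (6 equiv), THF (0.02 M), −78 °C to rt; AcOH quench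
Reagents that add atoms: none
Why: LiN(SiMe3)2 turns both methyl ketones into lithium enolates, and each enolate carbon adds to the carbonyl of the aroyl ester on the adjacent ring oxygen through a six-membered cyclic tetrahedral intermediate that collapses to a phenoxide and a 1,3-diketone, which a second equivalent of base per half deprotonates and thereby drives the transfer. This is the Baker-Venkataraman rearrangement, an intramolecular Claisen-type O-to-C acyl shift that is established for ortho-aroyloxyacetophenones, crowded biaryl cases included. The step forms C2–C3 and C2''–C3'', closes no ring and creates no stereocentre, and the racemic axis is not touched. The selectivity required is faithful delivery of each aroyl group to its own acetyl group: every acetyl is flanked by one ester and one benzyl ether, so only one acyl donor lies within reach, and low temperature with high dilution should suppress intermolecular crossover. A non-nucleophilic amide base avoids the ester cleavage that hydroxide could cause at the congested ring A of unit 1.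

Step 13
Reactants: 17 1-[2',4,6,6'-tetrakis(benzyloxy)-3'-{3-[4-(benzyloxy)phenyl]-3-oxopropanoyl}-2,4'-dihydroxybiphenyl-3-yl]-3-(4-methoxyphenyl)propane-1,3-dione
Product: 18 5,7-bis(benzyloxy)-8-{5,7-bis(benzyloxy)-2-[4-(benzyloxy)phenyl]-4-oxo-4H-chromen-6-yl}-2-(4-methoxyphenyl)-4H-chromen-4-one
Conditions: p-TsOH·H2O (0.4 equiv), toluene, 80 °C
Reagents that add atoms: none
Why: Acid-catalysed cyclodehydration, in which each phenol adds to the protonated aroyl carbonyl (6-exo-trig) and the resulting cyclic hemiketal loses water to give the 4-pyranone, and since only one phenol flanks each diketone the closures can give only the 8-linked and the 6''-linked flavone.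

Step 14
Reactants: 18 5,7-bis(benzyloxy)-8-{5,7-bis(benzyloxy)-2-[4-(benzyloxy)phenyl]-4-oxo-4H-chromen-6-yl}-2-(4-methoxyphenyl)-4H-chromen-4-one
Product: 19 8-[5,7-dihydroxy-2-(4-hydroxyphenyl)-4-oxo-4H-chromen-6-yl]-5,7-dihydroxy-2-(4-methoxyphenyl)-4H-chromen-4-one (CNP0310322.0)
Conditions: H2 (1 atm), 10% Pd/C, THF/MeOH 1:1, rt
Reagents that add atoms: none
Why: Catalytic hydrogenolysis should cleave all five aryl benzyl ethers under neutral conditions that spare the 4'-methyl ether and the C2=C3 bonds and that give no chance for acid-induced Wessely-Moser exchange of the 8- and 6-linked units.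

Compound list
1 | 2,4,6-trihydroxyacetophenone | CC(=O)c1c(O)cc(O)cc1O | starting material
2 | benzyl bromide | BrCc1ccccc1 | starting material
3 | 1-[2,4-bis(benzyloxy)-6-hydroxyphenyl]ethanone | CC(=O)c1c(O)cc(OCc2ccccc2)cc1OCc1ccccc1 | intermediate
4 | 1-[4,6-bis(benzyloxy)-2-hydroxy-3-iodophenyl]ethanone | CC(=O)c1c(O)c(I)c(OCc2ccccc2)cc1OCc1ccccc1 | intermediate
5 | 1-[4-(benzyloxy)-2,6-dihydroxyphenyl]ethanone | CC(=O)c1c(O)cc(OCc2ccccc2)cc1O | intermediate
6 | 1-[4-(benzyloxy)-2-hydroxy-6-(methoxymethoxy)phenyl]ethanone | CC(=O)c1c(O)cc(OCc2ccccc2)cc1OCOC | intermediate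
7 | 1-[4-(benzyloxy)-2-hydroxy-3-iodo-6-(methoxymethoxy)phenyl]ethanone | CC(=O)c1c(O)c(I)c(OCc2ccccc2)cc1OCOC | intermediate
8 | 1-[2,4-bis(benzyloxy)-3-iodo-6-(methoxymethoxy)phenyl]ethanone | CC(=O)c1c(OCc2ccccc2)c(I)c(OCc2ccccc2)cc1OCOC | intermediate
9 | 1-[2,4-bis(benzyloxy)-6-(methoxymethoxy)-3-(4,4,5,5-tetramethyl-1,3,2-dioxaborolan-2-yl)phenyl]ethanone | CC(=O)c1c(OCc2ccccc2)c(B2OC(C)(C)C(C)(C)O2)c(OCc2ccccc2)cc1OCOC | intermediate
10 | 1,1'-[2',4,6,6'-tetrakis(benzyloxy)-2-hydroxy-4'-(methoxymethoxy)biphenyl-3,3'-diyl]diethanone (racemic axis) | CC(=O)c1c(O)c(c(OCc2ccccc2)cc1OCc1ccccc1)-c1c(OCc2ccccc2)cc(OCOC)c(C(C)=O)c1OCc1ccccc1 | intermediate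
11 | 4-methoxybenzoyl chloride | COc1ccc(cc1)C(Cl)=O | starting material
12 | 3,3'-diacetyl-2',4,6,6'-tetrakis(benzyloxy)-4'-(methoxymethoxy)biphenyl-2-yl 4-methoxybenzoate | COc1ccc(cc1)C(=O)Oc1c(C(C)=O)c(OCc2ccccc2)cc(OCc2ccccc2)c1-c1c(OCc2ccccc2)cc(OCOC)c(C(C)=O)c1OCc1ccccc1 | intermediate
13 | 3,3'-diacetyl-2',4,6,6'-tetrakis(benzyloxy)-4'-hydroxybiphenyl-2-yl 4-methoxybenzoate | COc1ccc(cc1)C(=O)Oc1c(C(C)=O)c(OCc2ccccc2)cc(OCc2ccccc2)c1-c1c(OCc2ccccc2)cc(O)c(C(C)=O)c1OCc1ccccc1 | intermediate
14 | 4-(benzyloxy)benzoic acid | OC(=O)c1ccc(OCc2ccccc2)cc1 | starting material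
15 | 4-(benzyloxy)benzoyl chloride (not isolated) | ClC(=O)c1ccc(OCc2ccccc2)cc1 | intermediate
16 | 3,3'-diacetyl-2',4,6,6'-tetrakis(benzyloxy)-4'-{[4-(benzyloxy)benzoyl]oxy}biphenyl-2-yl 4-methoxybenzoate (precursor of the key step) | COc1ccc(cc1)C(=O)Oc1c(C(C)=O)c(OCc2ccccc2)cc(OCc2ccccc2)c1-c1c(OCc2ccccc2)cc(OC(=O)c2ccc(OCc3ccccc3)cc2)c(C(C)=O)c1OCc1ccccc1 | intermediate
17 | 1-[2',4,6,6'-tetrakis(benzyloxy)-3'-{3-[4-(benzyloxy)phenyl]-3-oxopropanoyl}-2,4'-dihydroxybiphenyl-3-yl]-3-(4-methoxyphenyl)propane-1,3-dione (drawn as the diketo tautomer) | COc1ccc(cc1)C(=O)CC(=O)c1c(OCc2ccccc2)cc(OCc2ccccc2)c(c1O)-c1c(OCc2ccccc2)cc(O)c(C(=O)CC(=O)c2ccc(OCc3ccccc3)cc2)c1OCc1ccccc1 | intermediate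
18 | 5,7-bis(benzyloxy)-8-{5,7-bis(benzyloxy)-2-[4-(benzyloxy)phenyl]-4-oxo-4H-chromen-6-yl}-2-(4-methoxyphenyl)-4H-chromen-4-one | COc1ccc(cc1)-c1cc(=O)c2c(OCc3ccccc3)cc(OCc3ccccc3)c(c2o1)-c1c(OCc2ccccc2)cc2oc(cc(=O)c2c1OCc1ccccc1)-c1ccc(OCc2ccccc2)cc1 | intermediate
19 | 8-[5,7-dihydroxy-2-(4-hydroxyphenyl)-4-oxo-4H-chromen-6-yl]-5,7-dihydroxy-2-(4-methoxyphenyl)-4H-chromen-4-one (CNP0310322.0, racemic axis) | COc1ccc(-c2cc(=O)c3c(O)cc(O)c(-c4c(O)cc5oc(-c6ccc(O)cc6)cc(=O)c5c4O)c3o2)cc1 | target

Total step count: 14.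
Longest linear sequence: 12 steps (1 through steps 3, 4, 5, 6, 7, 8, 9, 10, 11, 12, 13 and 14).

Steps most likely to fail

Step 8 (biaryl coupling). Transmetalation at a boron atom flanked by two benzyloxy groups may be too slow. Protodeboronation of the boronate and hydrodeiodination of the iodophenol could then overtake C–C bond formation. The fallback replaces cross-coupling by ligand coupling at tetravalent lead. It sets out from 8 and 3, comes back at 10, and makes steps 2 and 7 unnecessary. Iodide 8 is stannylated ((Bu3Sn)2, Pd(PPh3)4, toluene, 110 °C) to 1-[2,4-bis(benzyloxy)-6-(methoxymethoxy)-3-(tributylstannyl)phenyl]ethanone F1. Tin-lead exchange (Pb(OAc)4, Hg(OAc)2 cat., CHCl3, 40 °C) then gives [3-acetyl-2,6-bis(benzyloxy)-4-(methoxymethoxy)phenyl]lead triacetate F2. This reagent is combined with phenol 3 and pyridine in CHCl3 at 40 to 60 °C (Pinhey-Barton ortho-arylation). The aryl group is delivered from an aryloxylead intermediate to the only unsubstituted carbon ortho to the phenol. This mode of bond formation is known to tolerate heavy ortho substitution, and it should give 10 directly.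

Step 12 (double acyl transfer). The anisoate beside the axis may migrate more slowly than the remote ester. A poorly soluble polyanion or premature loss of one ester could then leave the transfer incomplete on one half. The fallback handles one half at a time, so that only one aroyl group is ever present. It sets out from 12 and comes back at 18.
- Treating 12 with LiN(SiMe3)2 in THF moves the single anisoyl group and gives 1-[3'-acetyl-2',4,6,6'-tetrakis(benzyloxy)-2-hydroxy-4'-(methoxymethoxy)biphenyl-3-yl]-3-(4-methoxyphenyl)propane-1,3-dione F3.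
- p-TsOH·H2O in toluene/i-PrOH at 80 °C closes the first pyranone and strips the MOM group. The product is 8-[3-acetyl-2,6-bis(benzyloxy)-4-hydroxyphenyl]-5,7-bis(benzyloxy)-2-(4-methoxyphenyl)-4H-chromen-4-one F4.
- Acylation with 15 (Et3N, DMAP, CH2Cl2) gives 2-acetyl-3,5-bis(benzyloxy)-4-[5,7-bis(benzyloxy)-2-(4-methoxyphenyl)-4-oxo-4H-chromen-8-yl]phenyl 4-(benzyloxy)benzoate F5.
- A second Baker-Venkataraman transfer with LiN(SiMe3)2 gives 1-{2,4-bis(benzyloxy)-3-[5,7-bis(benzyloxy)-2-(4-methoxyphenyl)-4-oxo-4H-chromen-8-yl]-6-hydroxyphenyl}-3-[4-(benzyloxy)phenyl]propane-1,3-dione F6.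
- p-TsOH·H2O in toluene then closes the second pyranone to 18.

Step 14 (global debenzylation). Partly deprotected biflavones may precipitate on the catalyst and stall the cleavage of the benzyl ethers next to the axis. Prolonged exposure could then start saturation of the C2=C3 bonds. The fallback swaps hydrogenolysis for Lewis-acid dealkylation. It sets out from 18, comes back at 19, and passes through no new compound (F0). The reagents are BCl3 in excess and pentamethylbenzene as benzyl cation trap, in CH2Cl2 from −78 °C to −40 °C, followed by a MeOH quench. The non-chelated 4'-methyl ether should not be cleaved at this temperature. The scavenger should prevent C-benzylation at C6 and C8''.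

Further compounds
F1 | step 8 | 1-[2,4-bis(benzyloxy)-6-(methoxymethoxy)-3-(tributylstannyl)phenyl]ethanone | CC(=O)c1c(OCc2ccccc2)c([Sn](CCCC)(CCCC)CCCC)c(OCc2ccccc2)cc1OCOC
F2 | step 8 | [3-acetyl-2,6-bis(benzyloxy)-4-(methoxymethoxy)phenyl]lead triacetate | CC(=O)O[Pb](OC(C)=O)(OC(C)=O)c1c(OCc2ccccc2)cc(OCOC)c(C(C)=O)c1OCc1ccccc1
F3 | step 12 | 1-[3'-acetyl-2',4,6,6'-tetrakis(benzyloxy)-2-hydroxy-4'-(methoxymethoxy)biphenyl-3-yl]-3-(4-methoxyphenyl)propane-1,3-dione | COc1ccc(cc1)C(=O)CC(=O)c1c(OCc2ccccc2)cc(OCc2ccccc2)c(c1O)-c1c(OCc2ccccc2)cc(OCOC)c(C(C)=O)c1OCc1ccccc1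
F4 | step 12 | 8-[3-acetyl-2,6-bis(benzyloxy)-4-hydroxyphenyl]-5,7-bis(benzyloxy)-2-(4-methoxyphenyl)-4H-chromen-4-one | COc1ccc(cc1)-c1cc(=O)c2c(OCc3ccccc3)cc(OCc3ccccc3)c(c2o1)-c1c(OCc2ccccc2)cc(O)c(C(C)=O)c1OCc1ccccc1
F5 | step 12 | 2-acetyl-3,5-bis(benzyloxy)-4-[5,7-bis(benzyloxy)-2-(4-methoxyphenyl)-4-oxo-4H-chromen-8-yl]phenyl 4-(benzyloxy)benzoate | COc1ccc(cc1)-c1cc(=O)c2c(OCc3ccccc3)cc(OCc3ccccc3)c(c2o1)-c1c(OCc2ccccc2)cc(OC(=O)c2ccc(OCc3ccccc3)cc2)c(C(C)=O)c1OCc1ccccc1
F6 | step 12 | 1-{2,4-bis(benzyloxy)-3-[5,7-bis(benzyloxy)-2-(4-methoxyphenyl)-4-oxo-4H-chromen-8-yl]-6-hydroxyphenyl}-3-[4-(benzyloxy)phenyl]propane-1,3-dione | COc1ccc(cc1)-c1cc(=O)c2c(OCc3ccccc3)cc(OCc3ccccc3)c(c2o1)-c1c(OCc2ccccc2)cc(O)c(C(=O)CC(=O)c2ccc(OCc3ccccc3)cc2)c1OCc1ccccc1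
F0 | step 14 | none | none
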